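**Strategy**

Numbering of the target: ring A = C1 (CMe2), C2 (CHBr), C3, C4, C5 (CHMe), C6 (spiro); ring B = C6, C7, C8 (CHBr), C9 (CMeCl), C10, C11. The route rests on cutting ring B at C6–C11 and C7–C8. An acid-catalysed Michael–aldol spiroannulation unites the ring A aldehyde (C7 as CHO on C6) with methyl vinyl ketone: it forges the quaternary bond C6–C11 on the face away from the axial C5 and C1 methyl groups, fixes the spiro centre and closes ring B as an enone that marks C8 for bromine and C9 for methyl and chlorine. Ring A arises by enantiospecific bromonium cyclisation of a geranate-derived dibromide.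

Key step: step 6

Remark (assumption): the L-fructose-derived enantiomer of the Shi ketone is taken as purchasable; atom numbers in the Why lines are those of the target as defined above.

**Route**

Step 1
Reactants: 1 methyl (2E)-3,7-dimethylocta-2,6-dienoate (methyl geranate)
Product: 2 methyl (2E)-5-[(2S)-3,3-dimethyloxiran-2-yl]-3-methylpent-2-enoate
Conditions: ent-Shi ketone (cat.), KHSO5, K2CO3, Bu4NHSO4 (cat.), MeCN–CH2(OMe)2–aq. Na2B4O7 buffer, 0 °C
Reagents that add atoms: potassium peroxymonosulfate (KHSO5), [K+].[O-]S(=O)(=O)OO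
Why: Shi asymmetric epoxidation; the chiral dioxirane attacks only the electron-rich trisubstituted alkene (the conjugated enoate is inert) through a spiro transition state, and the L-fructose-derived ketone should deliver the (S)-epoxide.

Step 2
Reactants: 2 methyl (2E)-5-[(2S)-3,3-dimethyloxiran-2-yl]-3-methylpent-2-enoate
Product: 3 methyl (2E,6R)-6,7-dibromo-3,7-dimethyloct-2-enoate
Conditions: Ph3PBr2, CH2Cl2, 0 → 23 °C
Reagents that add atoms: dibromotriphenylphosphorane (Ph3PBr2), BrP(Br)(c1ccccc1)(c1ccccc1)c1ccccc1
Why: deoxygenative dibromination of an epoxide; bromide opens the phosphonium-activated epoxide and the oxyphosphonium is then displaced, so the single stereocentre undergoes exactly one inversion (S C–O to R C–Br) whichever C–O bond breaks first.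

Step 3
Reactants: 3 methyl (2E,6R)-6,7-dibromo-3,7-dimethyloct-2-enoate
Product: 4 methyl (1S,5R)-5-bromo-2,6,6-trimethylcyclohex-2-ene-1-carboxylate
Conditions: (CF3)2CHOH, NaHCO3, 23 °C
Reagents that add atoms: none
Why: solvolytic bromonium-ion cation–olefin cyclisation; the tertiary bromide ionises with anchimeric help of the secondary bromine, the configurationally defined bromonium ion is opened at C1 by the alkene carbon C6 through a chair (bromine and ester equatorial, hence cis), and loss of a ring proton gives the C4=C5 alkene, so C2 stays R and C6 is set relative to it.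

Step 4
Reactants: 4 methyl (1S,5R)-5-bromo-2,6,6-trimethylcyclohex-2-ene-1-carboxylate
Product: 5 methyl (1S,3R,6S)-3-bromo-2,2,6-trimethylcyclohexane-1-carboxylate
Conditions: H2 (1 atm), PtO2, EtOAc, 23 °C
Reagents that add atoms: none
Why: heterogeneous syn-hydrogenation from the face opposite the axial C1 methyl should place the C5 methyl cis to the ester and to bromine (C5 = S); the neopentyl-type secondary bromide is expected to survive over PtO2.

Step 5
Reactants: 5 methyl (1S,3R,6S)-3-bromo-2,2,6-trimethylcyclohexane-1-carboxylate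
Product: 6 (1S,3R,6S)-3-bromo-2,2,6-trimethylcyclohexane-1-carbaldehyde
Conditions: i-Bu2AlH, CH2Cl2, −78 °C; aq. potassium sodium tartrate
Reagents that add atoms: none
Why: partial reduction of a hindered ester, whose tetrahedral aluminium hemiacetal persists at −78 °C and gives the aldehyde on hydrolysis; the α-centre is of no consequence because it is enolised in step 6.

Step 6
Reactants: 6 (1S,3R,6S)-3-bromo-2,2,6-trimethylcyclohexane-1-carbaldehyde; 7 but-3-en-2-one (methyl vinyl ketone)
Product: 9 (6R,8R,11S)-8-bromo-7,7,11-trimethylspiro[5.5]undec-1-en-3-one, via keto aldehyde 8 (not isolated)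
Conditions: H2SO4 (cat.), toluene, 45 → 110 °C (Dean–Stark)
Reagents that add atoms: methyl vinyl ketone (7), C=CC(C)=O
Why: Acid-catalysed enolisation of 6 and conjugate addition of the tetrasubstituted enol carbon C6 to protonated 7 form the quaternary bond C6–C11 (keto aldehyde 8); the methyl ketone enol (C8) then attacks the aldehyde carbon C7 and water is lost. The closest known reaction type is the acid-catalysed Robinson-type annulation of α,α-disubstituted aldehydes with methyl vinyl ketone to 4,4-disubstituted cyclohexenones. Ring B closes in the aldol step in the 6-(enolendo)-exo-trig mode. The only new stereocentre, C6, is controlled by ring A: in the chair with equatorial bromine the C5 methyl and one C1 methyl are axial on the same face, so C11 should enter from the opposite face, trans to the C5 methyl and to the C2 bromine. The step needs facial selectivity and C–C bond formation at a doubly flanked carbon; the locked chair secures the first, and the single α-hydrogen of 6 under base-free conditions (C2–Br untouched) favours the second.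

Step 7
Reactants: 9 (6R,8R,11S)-8-bromo-7,7,11-trimethylspiro[5.5]undec-1-en-3-one
Product: 11 (2S,6S,8R,11S)-2,8-dibromo-7,7,11-trimethylspiro[5.5]undecan-3-one, via lithium enolate 10 (not isolated)
Conditions: LiBH(s-Bu)3, THF, −78 °C; NBS, −78 → 0 °C; then LiBr (cat.), acetone, 23 °C
Reagents that add atoms: N-bromosuccinimide (NBS), O=C1CCC(=O)N1Br
Why: 1,4-hydride addition to the β-unsubstituted enone gives only the C8=C9 enolate, which NBS brominates at C8; bromide SN2 exchange should then equilibrate the α-bromo ketone to the equatorial bromide (cis to C1), because an axial bromine would clash with C5, the ring A carbon that is axial on ring B.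

Step 8
Reactants: 11 (2S,6S,8R,11S)-2,8-dibromo-7,7,11-trimethylspiro[5.5]undecan-3-one
Product: 12 (2S,3R,6S,8R,11S)-2,8-dibromo-3,7,7,11-tetramethylspiro[5.5]undecan-3-ol
Conditions: MeMgBr, Et2O–toluene, −78 °C
Reagents that add atoms: methylmagnesium bromide (MeMgBr), C[Mg]Br
Why: Grignard 1,2-addition to an α-bromo ketone at low temperature (halohydrin synthesis), expected mainly from the equatorial direction (axial OH); either C9 epimer serves, because this centre is re-formed in step 9.

Step 9
Reactants: 12 (2S,3R,6S,8R,11S)-2,8-dibromo-3,7,7,11-tetramethylspiro[5.5]undecan-3-ol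
Product: 13 (2R,5S,6S,8S,9S)-2,8-dibromo-9-chloro-1,1,5,9-tetramethylspiro[5.5]undecane
Conditions: HCl (g), CH2Cl2, −20 → 23 °C
Reagents that add atoms: hydrogen chloride, Cl
Why: SN1 chlorination of a tertiary alcohol; the cation should be bridged by the neighbouring C8 bromine on its own face so that chloride enters C9 from the opposite face (trans, both halogens equatorial), and any 9-bromo-8-chloro isomer from opening at C8 should return through the same ion pair to the more stable tertiary chloride.

**Compound list**

1 | methyl (2E)-3,7-dimethylocta-2,6-dienoate (methyl geranate) | COC(=O)/C=C(\C)CCC=C(C)C | starting material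
2 | methyl (2E)-5-[(2S)-3,3-dimethyloxiran-2-yl]-3-methylpent-2-enoate | COC(=O)/C=C(\C)CC[C@@H]1OC1(C)C | intermediate
3 | methyl (2E,6R)-6,7-dibromo-3,7-dimethyloct-2-enoate | COC(=O)/C=C(\C)CC[C@@H](Br)C(C)(C)Br | intermediate
4 | methyl (1S,5R)-5-bromo-2,6,6-trimethylcyclohex-2-ene-1-carboxylate | COC(=O)[C@H]1C(C)=CC[C@@H](Br)C1(C)C | intermediate
5 | methyl (1S,3R,6S)-3-bromo-2,2,6-trimethylcyclohexane-1-carboxylate | COC(=O)[C@H]1[C@@H](C)CC[C@@H](Br)C1(C)C | intermediate
6 | (1S,3R,6S)-3-bromo-2,2,6-trimethylcyclohexane-1-carbaldehyde | O=C[C@H]1[C@@H](C)CC[C@@H](Br)C1(C)C | intermediate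
7 | but-3-en-2-one (methyl vinyl ketone) | C=CC(C)=O | starting material
8 | (1S,3R,6S)-3-bromo-2,2,6-trimethyl-1-(3-oxobutyl)cyclohexane-1-carbaldehyde | O=C[C@@]1(CCC(C)=O)[C@@H](C)CC[C@@H](Br)C1(C)C | intermediate
9 | (6R,8R,11S)-8-bromo-7,7,11-trimethylspiro[5.5]undec-1-en-3-one | C[C@H]1CC[C@@H](Br)C(C)(C)[C@]12CCC(=O)C=C2 | intermediate
10 | lithium (6S,8R,11S)-8-bromo-7,7,11-trimethylspiro[5.5]undec-2-en-3-olate | C[C@H]1CC[C@@H](Br)C(C)(C)[C@]12CCC([O-])=CC2.[Li+] | intermediate
11 | (2S,6S,8R,11S)-2,8-dibromo-7,7,11-trimethylspiro[5.5]undecan-3-one | C[C@H]1CC[C@@H](Br)C(C)(C)[C@]12CCC(=O)[C@@H](Br)C2 | intermediate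
12 | (2S,3R,6S,8R,11S)-2,8-dibromo-3,7,7,11-tetramethylspiro[5.5]undecan-3-ol | C[C@H]1CC[C@@H](Br)C(C)(C)[C@]12CC[C@@](C)(O)[C@@H](Br)C2 | intermediate
13 | (2R,5S,6S,8S,9S)-2,8-dibromo-9-chloro-1,1,5,9-tetramethylspiro[5.5]undecane | C[C@H]1CC[C@@H](Br)C(C)(C)[C@]12CC[C@](C)(Cl)[C@@H](Br)C2 | target

**Count and risks**

Total step count: 9. Longest linear sequence: 9.

Steps most likely to fail:

Step 6 (key step). The conjugate addition at the fully substituted enol carbon, flanked by CMe2 and CHMe, may be too slow, so that polymerisation of the vinyl ketone or self-condensation takes over; facial selectivity could also be eroded if ring A reacts through its other chair. The fallback sets out from ester 5 and comes back at enone 9. Deprotonation of 5 (LiN(i-Pr)2, THF–DMPU, −78 °C) and alkylation of the ester enolate with 2-(2-iodoethyl)-2-methyl-1,3-dioxolane, anti to the axial methyl groups, should give methyl (1S,3R,6S)-3-bromo-2,2,6-trimethyl-1-[2-(2-methyl-1,3-dioxolan-2-yl)ethyl]cyclohexane-1-carboxylate F1. Reduction with i-Bu2AlH (−78 °C) should give (1S,3R,6S)-3-bromo-2,2,6-trimethyl-1-[2-(2-methyl-1,3-dioxolan-2-yl)ethyl]cyclohexane-1-carbaldehyde F2. TsOH in wet acetone, then toluene at reflux, unmasks the methyl ketone and closes ring B by aldol condensation to 9.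

Step 9. The capture of the tertiary cation may lose regio- or stereocontrol (chloride arriving before bromine bridging, opening at the secondary carbon without return, or elimination to an alkene). The fallback sets out from enone 9 and comes back at target 13. Conjugate reduction (LiBH(s-Bu)3) and trapping with PhNTf2 should give (6S,8R,11S)-8-bromo-7,7,11-trimethylspiro[5.5]undec-2-en-3-yl trifluoromethanesulfonate F3. Me2CuLi should convert it into (6S,8R,11S)-8-bromo-3,7,7,11-tetramethylspiro[5.5]undec-2-ene F4. Anti addition of BrCl (NBS, Et4NCl, CH2Cl2, −78 °C) from the exposed face with diaxial opening should first give (2R,3R,6S,8R,11S)-3,8-dibromo-2-chloro-3,7,7,11-tetramethylspiro[5.5]undecane F5. Warming in nitromethane should isomerise it to the diequatorial isomer 13 by 1,2-interchange of the two halogens through the bromonium chloride ion pair, the diaxial-to-diequatorial rearrangement known for 5,6-dihalo steroids.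

Step 3. The conjugated alkene may be too weak a π-nucleophile, so that ion-pair return, elimination to an allylic bromide or capture by solvent competes with ring closure. The fallback sets out from dibromide 3 and comes back at aldehyde 6. Reduction of the ester (i-Bu2AlH, CH2Cl2, −78 → 0 °C) should give the electron-richer (2E,6R)-6,7-dibromo-3,7-dimethyloct-2-en-1-ol F6. The same solvolysis ((CF3)2CHOH, NaHCO3) should cyclise it to [(1S,5R)-5-bromo-2,6,6-trimethylcyclohex-2-en-1-yl]methanol F7. Hydrogenation (H2, PtO2) should give [(1S,3R,6S)-3-bromo-2,2,6-trimethylcyclohexyl]methanol F8, and Dess–Martin oxidation leads to 6.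

**Further compounds**

F1 | step 6 | methyl (1S,3R,6S)-3-bromo-2,2,6-trimethyl-1-[2-(2-methyl-1,3-dioxolan-2-yl)ethyl]cyclohexane-1-carboxylate | COC(=O)[C@@]1(CCC2(C)OCCO2)[C@@H](C)CC[C@@H](Br)C1(C)C
F2 | step 6 | (1S,3R,6S)-3-bromo-2,2,6-trimethyl-1-[2-(2-methyl-1,3-dioxolan-2-yl)ethyl]cyclohexane-1-carbaldehyde | O=C[C@@]1(CCC2(C)OCCO2)[C@@H](C)CC[C@@H](Br)C1(C)C
F3 | step 9 | (6S,8R,11S)-8-bromo-7,7,11-trimethylspiro[5.5]undec-2-en-3-yl trifluoromethanesulfonate | C[C@H]1CC[C@@H](Br)C(C)(C)[C@]12CCC(OS(=O)(=O)C(F)(F)F)=CC2
F4 | step 9 | (6S,8R,11S)-8-bromo-3,7,7,11-tetramethylspiro[5.5]undec-2-ene | C[C@H]1CC[C@@H](Br)C(C)(C)[C@]12CCC(C)=CC2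
F5 | step 9 | (2R,3R,6S,8R,11S)-3,8-dibromo-2-chloro-3,7,7,11-tetramethylspiro[5.5]undecane | C[C@H]1CC[C@@H](Br)C(C)(C)[C@]12CC[C@@](C)(Br)[C@H](Cl)C2
F6 | step 3 | (2E,6R)-6,7-dibromo-3,7-dimethyloct-2-en-1-ol | OC/C=C(\C)CC[C@@H](Br)C(C)(C)Br
F7 | step 3 | [(1S,5R)-5-bromo-2,6,6-trimethylcyclohex-2-en-1-yl]methanol | OC[C@H]1C(C)=CC[C@@H](Br)C1(C)C
F8 | step 3 | [(1S,3R,6S)-3-bromo-2,2,6-trimethylcyclohexyl]methanol | OC[C@H]1[C@@H](C)CC[C@@H](Br)C1(C)C
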